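**Retrosynthetic overview**

- With the chain numbered C1' (benzylic) to C17', the strategy rests on C15', the only stereocentre. It is a secondary carbinol carbon flanked by the ethyl group C16'–C17' and the methylene C14', the pattern left when a boron-bound ethyl group and a carbon electrophile add across a vinyl group.
- C15'–O is traced back to C15'–B (stereoretentive oxidation). C15'–C16' and C13'–C14' are then cut together in a three-component conjunctive coupling of ethylboronic acid pinacol ester, vinylmagnesium bromide (C14', C15') and an (E)-alkenyl bromide carrying C1'–C13' and the arene.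
- The alkenyl bromide is built from the aryl bromide and 1,11-dibromoundecane (aryl C5–C1' bond, copper catalysis), lithium acetylide (C11'–C12' bond) and hydrozirconation–bromination.
- The benzene ring (oxygen at C1 and C3, chain at C5) is bought and no ring is formed. The phenols travel as benzyl ethers in place of methyl ethers, so that one final hydrogenation saturates C12'=C13' and frees both phenols without exposing the free carbinol to BBr3.

Key step: step 4

Assumption: 1,3-bis(benzyloxy)-5-bromobenzene is taken as a catalogue compound, and the (Sp,Sp) antipode of the Mandyphos ligand is taken to be the one leading to the (S)-boronate. Both antipodes are sold, so should a Mosher ester check on the alcohol of step 5 show the opposite sense, the mirror-image ligand is used with nothing else changed.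

**Route**

Step 1
Reactants: 1 1,3-bis(benzyloxy)-5-bromobenzene; 2 1,11-dibromoundecane
Product: 4 1,3-bis(benzyloxy)-5-(11-bromoundecyl)benzene, via arylmagnesium bromide 3 (not isolated)
Conditions: Mg, THF, 50 °C; then 2 (3 equiv), Li2CuCl4 (5 mol%), THF, −10 °C→rt
Reagents that add atoms: none
Why: Kochi coupling (Li2CuCl4-catalysed sp2–sp3 cross-coupling of an aryl Grignard reagent with a primary alkyl bromide), in which the threefold excess of the symmetrical dibromide should keep arylation at both ends low and the benzyl ethers are inert to the Grignard reagent.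

Step 2
Reactants: 4 1,3-bis(benzyloxy)-5-(11-bromoundecyl)benzene
Product: 5 1,3-bis(benzyloxy)-5-(tridec-12-yn-1-yl)benzene
Conditions: LiC≡CH·H2NCH2CH2NH2 (1.5 equiv), DMSO, 10 °C→rt
Reagents that add atoms: lithium acetylide–ethylenediamine complex, [Li]C#C.NCCN
Why: SN2 alkylation of lithium acetylide by the unhindered primary bromide in dipolar aprotic DMSO, a standard terminal-alkyne homologation that forms C11'–C12' and leaves aryl benzyl ethers untouched.

Step 3
Reactants: 5 1,3-bis(benzyloxy)-5-(tridec-12-yn-1-yl)benzene
Product: 7 (E)-1,3-bis(benzyloxy)-5-(13-bromotridec-12-en-1-yl)benzene, via alkenylzirconocene chloride 6 (not isolated)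
Conditions: Cp2Zr(H)Cl (1.2 equiv), THF, rt; then NBS (1.2 equiv), −20→0 °C, dark
Reagents that add atoms: N-bromosuccinimide, O=C1CCC(=O)N1Br
Why: Schwartz hydrozirconation adds Zr–H syn across the terminal alkyne with zirconium on C13', and bromodezirconation by N-bromosuccinimide proceeds with retention to the (E)-1-bromoalkene, the C–Zr bond being expected to react far faster at low temperature than the alkoxy-rich arene when the brominating agent is matched to zirconium.

Step 4
Reactants: 7 (E)-1,3-bis(benzyloxy)-5-(13-bromotridec-12-en-1-yl)benzene; 8 ethylboronic acid pinacol ester; 9 vinylmagnesium bromide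
Product: 11 (S,E)-2-{17-[3,5-bis(benzyloxy)phenyl]heptadec-5-en-3-yl}-4,4,5,5-tetramethyl-1,3,2-dioxaborolane, via vinyl(ethyl)boronate complex 10 (not isolated)
Conditions: 8, NaOTf (2.4 equiv), THF, 0 °C; 9 (1.2 equiv), 0 °C→rt; then 7 (1.0 equiv), Pd(OAc)2 (2 mol%), (Sp,Sp)-1,1'-bis[bis(4-methoxy-3,5-dimethylphenyl)phosphino]-2,2'-bis[(R)-(dimethylamino)(phenyl)methyl]ferrocene (Mandyphos, 2.4 mol%), THF, 40–60 °C
Reagents that add atoms: none
Why: This is a palladium-catalysed enantioselective conjunctive cross-coupling (metal-induced 1,2-metallate rearrangement), the closest known reaction class being the coupling of Grignard-derived vinylboron ate complexes with C(sp2) halides in the presence of NaOTf. Ate complex 10 forms from 8 and 9, NaOTf driving its formation and later stripping bromide from palladium; zerovalent palladium bearing the Mandyphos ligand inserts into the C13'–Br bond of 7, the resulting cationic alkenyl divalent palladium species binds the vinyl group of 10, and ethyl shifts from boron to C15' anti to palladium as palladium bonds C14'; reductive elimination then forms C13'–C14' with the E geometry of 7 kept. No ring is closed. The only new stereocentre, C15', is set by the chiral bisphosphine alone, which fixes the alkene face held by palladium and hence the face to which ethyl migrates, all three partners being achiral. The step needs enantioselectivity and the conjunctive path in preference to direct vinyl transfer (Suzuki–Miyaura diene formation) or β-hydride loss; the wide-bite-angle ligand disfavours transmetalation, ethyl is a simple primary migrating group, the bromide is unhindered, and the benzyloxyarene is remote.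

Step 5
Reactants: 11 (S,E)-2-{17-[3,5-bis(benzyloxy)phenyl]heptadec-5-en-3-yl}-4,4,5,5-tetramethyl-1,3,2-dioxaborolane
Product: 12 (S,E)-17-[3,5-bis(benzyloxy)phenyl]heptadec-5-en-3-ol
Conditions: 30% H2O2, 3 M NaOH, THF, 0 °C→rt
Reagents that add atoms: hydrogen peroxide, OO
Why: Oxidation of a secondary alkylboronic ester by hydroperoxide, in which C15' migrates from boron to oxygen with retention so that the (S)-C–B centre becomes the (S)-carbinol, while the alkene and benzyl ethers are inert to basic peroxide.

Step 6
Reactants: 12 (S,E)-17-[3,5-bis(benzyloxy)phenyl]heptadec-5-en-3-ol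
Product: 13 Hansfordiol C [(S)-5-(15-hydroxyheptadecyl)benzene-1,3-diol]
Conditions: H2 (1 atm), Pd/C (10 wt%), EtOAc/EtOH, rt
Reagents that add atoms: none
Why: Heterogeneous catalytic hydrogenation saturates the disubstituted C12'=C13' alkene and hydrogenolyses both aryl benzyl ethers in one operation; the C15' carbinol is neither allylic nor benzylic, so its C–O bond and configuration should be untouched, and mild conditions keep palladium-mediated double-bond migration minor.

**Compound list**

1 | 1,3-bis(benzyloxy)-5-bromobenzene | Brc1cc(OCc2ccccc2)cc(OCc2ccccc2)c1 | starting material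
2 | 1,11-dibromoundecane | BrCCCCCCCCCCCBr | starting material
3 | 3,5-bis(benzyloxy)phenylmagnesium bromide | Br[Mg]c1cc(OCc2ccccc2)cc(OCc2ccccc2)c1 | intermediate
4 | 1,3-bis(benzyloxy)-5-(11-bromoundecyl)benzene | BrCCCCCCCCCCCc1cc(OCc2ccccc2)cc(OCc2ccccc2)c1 | intermediate
5 | 1,3-bis(benzyloxy)-5-(tridec-12-yn-1-yl)benzene | C#CCCCCCCCCCCCc1cc(OCc2ccccc2)cc(OCc2ccccc2)c1 | intermediate
6 | (E)-{13-[3,5-bis(benzyloxy)phenyl]tridec-1-en-1-yl}chlorobis(cyclopentadienyl)zirconium (cyclopentadienyl rings drawn σ-bonded) | Cl[Zr](/C=C/CCCCCCCCCCCc1cc(OCc2ccccc2)cc(OCc2ccccc2)c1)(C1C=CC=C1)C1C=CC=C1 | intermediate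
7 | (E)-1,3-bis(benzyloxy)-5-(13-bromotridec-12-en-1-yl)benzene | Br/C=C/CCCCCCCCCCCc1cc(OCc2ccccc2)cc(OCc2ccccc2)c1 | intermediate
8 | ethylboronic acid pinacol ester (2-ethyl-4,4,5,5-tetramethyl-1,3,2-dioxaborolane) | CCB1OC(C)(C)C(C)(C)O1 | starting material
9 | vinylmagnesium bromide | C=C[Mg]Br | starting material
10 | bromomagnesium ethyl(vinyl)(pinacolato)borate | CC[B-]1(C=C)OC(C)(C)C(C)(C)O1.[Mg+]Br | intermediate
11 | (S,E)-2-{17-[3,5-bis(benzyloxy)phenyl]heptadec-5-en-3-yl}-4,4,5,5-tetramethyl-1,3,2-dioxaborolane | CC[C@H](B1OC(C)(C)C(C)(C)O1)C/C=C/CCCCCCCCCCCc1cc(OCc2ccccc2)cc(OCc2ccccc2)c1 | intermediate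
12 | (S,E)-17-[3,5-bis(benzyloxy)phenyl]heptadec-5-en-3-ol | CC[C@H](O)C/C=C/CCCCCCCCCCCc1cc(OCc2ccccc2)cc(OCc2ccccc2)c1 | intermediate
13 | Hansfordiol C, (S)-5-(15-hydroxyheptadecyl)benzene-1,3-diol | CC[C@H](O)CCCCCCCCCCCCCCc1cc(O)cc(O)c1 | target

**Step count**

Total step count: 6. Longest linear sequence: 6 steps (1 → 4 → 5 → 7 → 11 → 12 → 13).

**Steps most likely to fail**

1. Step 4 (key step). Possible failures are stalled conversion through incomplete ate-complex formation or bromide inhibition of the catalyst, direct vinyl transfer to palladium in place of the 1,2-shift, and weak facial discrimination for the small ethyl migrating group. The fallback takes C15' from the chiral pool; it sets out from 5 and comes back to the route at 13. Deprotonation of 5 with n-BuLi (THF, −78 °C) gives the lithium acetylide of 5 F1. With BF3·OEt2 this opens commercial (S)-1,2-epoxybutane at its CH2 terminus (Yamaguchi alkynylation, configuration of the epoxide carbon untouched) to give (S)-17-[3,5-bis(benzyloxy)phenyl]heptadec-5-yn-3-ol F2. Hydrogenation over Pd/C as in step 6 then saturates the alkyne and removes both benzyl groups to give 13.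

2. Step 3. Possible failures are competing electrophilic bromination of the electron-rich dialkoxyarene by N-bromosuccinimide and incomplete hydrozirconation. The fallback installs the alkenyl bromide before the arene is present; it sets out from 2 and comes back at 7. Excess 2 with LiC≡CH·H2NCH2CH2NH2 in DMSO gives 13-bromotridec-1-yne F3. Cp2Zr(H)Cl converts it into (E)-(13-bromotridec-1-en-1-yl)chlorobis(cyclopentadienyl)zirconium F4, and N-bromosuccinimide gives (E)-1,13-dibromotridec-1-ene F5. Arylmagnesium bromide 3 (from 1) with catalytic Li2CuCl4 then couples at the sp3 C–Br bond only, the alkenyl bromide being inert to copper catalysis at 0 °C, to give 7.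

3. Step 1. Possible failures are arylation at both ends of the dibromide, sluggish aryl–alkyl coupling and biaryl homocoupling of the Grignard reagent. The fallback reverses the polarity of the aryl–C1' bond formation; it sets out from 1 and comes back at 4. Hydroboration of commercial 11-bromoundec-1-ene with 9-borabicyclo[3.3.1]nonane gives 9-(11-bromoundecyl)-9-borabicyclo[3.3.1]nonane F6. B-alkyl Suzuki–Miyaura coupling of this with 1 (PdCl2(dppf), K3PO4, THF/DMF/H2O, 50 °C) gives 4, since palladium inserts into the aryl C–Br bond in preference to the primary alkyl C–Br bond.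

**Further compounds**

F1 | step 4 | lithium acetylide of 5, lithium 13-[3,5-bis(benzyloxy)phenyl]tridec-1-yn-1-ide | [Li]C#CCCCCCCCCCCCc1cc(OCc2ccccc2)cc(OCc2ccccc2)c1
F2 | step 4 | (S)-17-[3,5-bis(benzyloxy)phenyl]heptadec-5-yn-3-ol | CC[C@H](O)CC#CCCCCCCCCCCCc1cc(OCc2ccccc2)cc(OCc2ccccc2)c1
F3 | step 3 | 13-bromotridec-1-yne | C#CCCCCCCCCCCCBr
F4 | step 3 | (E)-(13-bromotridec-1-en-1-yl)chlorobis(cyclopentadienyl)zirconium | Cl[Zr](/C=C/CCCCCCCCCCCBr)(C1C=CC=C1)C1C=CC=C1
F5 | step 3 | (E)-1,13-dibromotridec-1-ene | Br/C=C/CCCCCCCCCCCBr
F6 | step 1 | 9-(11-bromoundecyl)-9-borabicyclo[3.3.1]nonane | BrCCCCCCCCCCCB1C2CCCC1CCC2
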